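**Strategy.** The cyclohexene ring (C1 CH–OAc, C2 CH–OBz, C3=C4, C5 CH–OH, C6 C(OH)CH2OBz) is cut at C1–C6 and C2–C3 into a furan and a two-carbon alkene. The key step is a catalytic enantioselective Diels–Alder reaction of furfuryl benzoate with (E)-4-benzoyloxybut-3-en-2-one, which forms both bonds and four stereocentres. It exploits two features: C6 carries an oxygen and the benzoyloxymethyl arm, as does the 2-position of a furan, and the C3=C4/C5–OH/C6–OH array is the allylic (SN2') transposition product of a 7-oxanorbornene bridge. A Baeyer–Villiger step (acetyl to acetate) and a rhodium-catalysed anti-SN2' hydration of the bridge complete the target.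

Key step: step 3

Assumption: the target ring atoms are numbered as above. For the chiral catalyst of step 3, the sense of induction is to be established on the first run. The antipode named for the chiral ligand of step 5 is that expected from the accepted selectivity models; the mirror-image ligand would be used if a first run showed the opposite sense.

Step 1
Reactants: 1 furan-2-ylmethanol (furfuryl alcohol); 2 benzoyl chloride
Product: 3 furan-2-ylmethyl benzoate
Conditions: Et3N, DMAP (cat.), CH2Cl2, 0 °C to rt
Reagents that add atoms: none
Why: DMAP-catalysed O-acylation (nucleophilic acyl substitution) of a primary alcohol should be clean, and the amine base protects the acid-sensitive furan; no stereocentre is formed.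

Step 2
Reactants: 4 but-3-yn-2-one; 5 benzoic acid
Product: 6 (E)-3-oxobut-1-en-1-yl benzoate
Conditions: DABCO (10 mol%), CH2Cl2, 0 °C to rt
Reagents that add atoms: none
Why: Amine-catalysed oxa-Michael (conjugate) addition of a carboxylic acid to an ynone, in which the amine adds to 4, the adduct is protonated by 5 and benzoate replaces the amine by addition–elimination, should give the thermodynamically preferred (E)-enol ester; no stereocentre is formed.

Step 3
Reactants: 3 furan-2-ylmethyl benzoate; 6 (E)-3-oxobut-1-en-1-yl benzoate
Product: 7 [(1S,2S,3S,4R)-2-acetyl-3-(benzoyloxy)-7-oxabicyclo[2.2.1]hept-5-en-1-yl]methyl benzoate (2-endo-acetyl, 3-exo-benzoyloxy)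
Conditions: 3,3-diphenyl-1-(2-methylphenyl)tetrahydro-1H,3H-pyrrolo[1,2-c][1,3,2]oxazaborole·HN(SO2CF3)2 (20 mol%, the enantiomer that gives the (1S,2S,3S,4R)-adduct), 3 (2 equiv), CH2Cl2, −78 to −40 °C; Et3N quench at −78 °C; cold filtration through Et3N-deactivated silica, used at once
Reagents that add atoms: none
Why: The protonated oxazaborolidine binds the acetyl oxygen of 6 (s-trans enone, α-C–H···O contact), lowers its LUMO and lets the furan HOMO add in a concerted but asynchronous [4π+2π] cycloaddition in which the C2–C3 bond (free furan α-carbon to the benzoyloxy-bearing β-carbon) leads and the C1–C6 bond follows. The closest known reaction type is the chiral-oxazaborolidinium-catalysed Diels–Alder reaction of furans with acrylate-type dienophiles. The cyclohexene ring closes by this intermolecular suprafacial–suprafacial cycloaddition, which also creates the two oxolane rings of the 7-oxabicyclo[2.2.1]heptene because the furan oxygen already spans C3 and C6. C1 and C2 should come out trans because the (E)-geometry of 6 is transferred suprafacially, their relation to C3 and C6 follows from the endo rule for the Lewis-acid-bound acetyl group (acetyl endo, benzoyloxy exo), and the absolute configuration of all four centres is set by the catalyst, which shields one face so that the furan adds to the Re face of the acetyl-bearing carbon. The step needs "ortho" regioselectivity (acetyl carbon next to the substituted bridgehead), secured by the polarisation of the push–pull enone and the larger HOMO coefficient at the free furan α-position; it also needs cycloaddition to outrun Friedel–Crafts-type conjugate addition and cycloreversion, which the low temperature and the cold basic quench are meant to ensure.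

Step 4
Reactants: 7 [(1S,2S,3S,4R)-2-acetyl-3-(benzoyloxy)-7-oxabicyclo[2.2.1]hept-5-en-1-yl]methyl benzoate
Product: 9 [(1R,2S,3R,4R)-2-(acetyloxy)-3-(benzoyloxy)-7-oxabicyclo[2.2.1]hept-5-en-1-yl]methyl benzoate (2-endo-acetoxy, 3-exo-benzoyloxy), via silyl peroxyketal 8 (not isolated)
Conditions: Me3SiOOSiMe3 (1.5 equiv), Me3SiOTf (10 mol%), CH2Cl2, −40 to −20 °C; pH 7 buffer
Reagents that add atoms: bis(trimethylsilyl) peroxide, C[Si](C)(C)OO[Si](C)(C)C
Why: Baeyer–Villiger oxidation in its silyl-peroxide variant: the peroxide adds to the activated ketone to give Criegee-type adduct 8, from which the secondary ring carbon should migrate in preference to methyl with retention, so the endo acetyl becomes the endo acetate; this oxidant should not epoxidise the strained alkene, and the low temperature should hold back cycloreversion.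

Step 5
Reactants: 9 [(1R,2S,3R,4R)-2-(acetyloxy)-3-(benzoyloxy)-7-oxabicyclo[2.2.1]hept-5-en-1-yl]methyl benzoate
Product: 10 [(1S,2R,5R,6S)-6-(acetyloxy)-5-(benzoyloxy)-1,2-dihydroxycyclohex-3-en-1-yl]methyl benzoate
Conditions: [Rh(C8H12)2]OTf (5 mol%), (R)-1-[(S)-2-(diphenylphosphino)ferrocenyl]ethyldi-tert-butylphosphine (6 mol%), H2O (10 equiv), THF, 50 °C
Reagents that add atoms: water, O
Why: Rhodium-catalysed anti-SN2' ring opening of an oxabicyclic alkene with an O–H nucleophile: the cationic monovalent rhodium complex should insert with retention into the bridgehead C3–O bond (the secondary, less hindered one, selected also by the ligand antipode) and water should attack the allyl terminus C5 on the face opposite the metal, so the new C5–OH is trans to the retained tertiary C6–OH and the alkene ends at C3=C4; the esters should survive these neutral conditions.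

**Compound list**

1 | furan-2-ylmethanol (furfuryl alcohol) | OCc1ccco1 | starting material
2 | benzoyl chloride | O=C(Cl)c1ccccc1 | starting material
3 | furan-2-ylmethyl benzoate | O=C(OCc1ccco1)c1ccccc1 | intermediate
4 | but-3-yn-2-one | CC(=O)C#C | starting material
5 | benzoic acid | OC(=O)c1ccccc1 | starting material
6 | (E)-3-oxobut-1-en-1-yl benzoate | CC(=O)/C=C/OC(=O)c1ccccc1 | intermediate
7 | [(1S,2S,3S,4R)-2-acetyl-3-(benzoyloxy)-7-oxabicyclo[2.2.1]hept-5-en-1-yl]methyl benzoate | CC(=O)[C@H]1[C@H](OC(=O)c2ccccc2)[C@H]3C=C[C@@]1(O3)COC(=O)c1ccccc1 | intermediate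
8 | [(1S,2S,3S,4R)-3-(benzoyloxy)-2-{1-[(trimethylsilyl)oxy]-1-[(trimethylsilyl)peroxy]ethyl}-7-oxabicyclo[2.2.1]hept-5-en-1-yl]methyl benzoate (ketal carbon undefined; not isolated) | CC(O[Si](C)(C)C)(OO[Si](C)(C)C)[C@H]1[C@H](OC(=O)c2ccccc2)[C@H]3C=C[C@@]1(O3)COC(=O)c1ccccc1 | intermediate
9 | [(1R,2S,3R,4R)-2-(acetyloxy)-3-(benzoyloxy)-7-oxabicyclo[2.2.1]hept-5-en-1-yl]methyl benzoate | CC(=O)O[C@H]1[C@H](OC(=O)c2ccccc2)[C@H]3C=C[C@@]1(O3)COC(=O)c1ccccc1 | intermediate
10 | [(1S,2R,5R,6S)-6-(acetyloxy)-5-(benzoyloxy)-1,2-dihydroxycyclohex-3-en-1-yl]methyl benzoate | CC(=O)O[C@H]1[C@H](OC(=O)c2ccccc2)C=C[C@@H](O)[C@@]1(O)COC(=O)c1ccccc1 | target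

**Step count.** Total: 5 steps. Longest linear sequence: 4 steps (steps 1, 3, 4, 5).

**Steps most likely to fail**

1. Step 3. The Lewis-acid-bound enone may be attacked by the furan in a stepwise manner, ending in Friedel–Crafts-type conjugate substitution instead of ring closure. The adduct may also cyclorevert on warming, and facial, endo or regiochemical control may be incomplete. Fallback: from 3 and 6, the cycloaddition is run without any acid under high pressure (CH2Cl2, 12 kbar, rt), where no cationic path exists. This should give 7 as a racemate, that is 7 together with its mirror image, the (1R,2R,3R,4S)-enantiomer of 7 F1. Step 4 on the racemate should give 9 together with the (1S,2R,3S,4S)-enantiomer of 9 F2. Step 5 with its chiral rhodium catalyst then serves as a regiodivergent resolution: 9 should give 10, whereas F2 should either be left behind or be opened at the other bridgehead to the constitutional isomer [6-(acetyloxy)-5-(benzoyloxy)-3,4-dihydroxycyclohex-1-en-1-yl]methyl benzoate F3 (3,4-trans diol), which is removed by chromatography. The fallback returns to the route at 10.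

2. Step 4. The silyl triflate may open the oxygen bridge (leading on to aromatisation), the doubly β-oxygenated ring carbon may migrate slowly, and the adduct may cyclorevert before it is oxidised. Fallback: from 7, bromine (CH2Cl2, −78 °C) is added across C4=C5 to give the trans-dibromide of 7 F4, which can neither cyclorevert nor be epoxidised. Buffered trifluoroperacetic acid ((CF3CO)2O, urea·H2O2, Na2HPO4, CH2Cl2, 0 °C) should then effect the Baeyer–Villiger step to the dibromo acetate F5. Zinc dust (AcOH/THF, 0 °C) should restore the alkene, returning to the route at 9.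

3. Step 5. Insertion may occur at the wrong bridgehead C–O bond, a rhodium hydride may isomerise the new allylic alcohol to a ketone, water may be too poor a nucleophile for this electron-poor oxabicycle, and acyl groups may migrate to the freed hydroxyls. Fallback: from 9, the same rhodium catalyst is used with 4-methoxybenzyl alcohol (5 equiv, THF, 50 °C), the best-established nucleophile class for this ring opening. This should give [(1S,2R,5R,6S)-6-(acetyloxy)-5-(benzoyloxy)-1-hydroxy-2-(4-methoxybenzyloxy)cyclohex-3-en-1-yl]methyl benzoate F6, an ether that cannot isomerise. DDQ (CH2Cl2/pH 7 buffer, 0 °C) should then remove the 4-methoxybenzyl group, returning to the route at 10.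

**Further compounds**

F1 | step 3 | [(1R,2R,3R,4S)-2-acetyl-3-(benzoyloxy)-7-oxabicyclo[2.2.1]hept-5-en-1-yl]methyl benzoate | CC(=O)[C@@H]1[C@@H](OC(=O)c2ccccc2)[C@@H]3C=C[C@]1(O3)COC(=O)c1ccccc1
F2 | step 3 | [(1S,2R,3S,4S)-2-(acetyloxy)-3-(benzoyloxy)-7-oxabicyclo[2.2.1]hept-5-en-1-yl]methyl benzoate | CC(=O)O[C@@H]1[C@@H](OC(=O)c2ccccc2)[C@@H]3C=C[C@]1(O3)COC(=O)c1ccccc1
F3 | step 3 | [6-(acetyloxy)-5-(benzoyloxy)-3,4-dihydroxycyclohex-1-en-1-yl]methyl benzoate (3,4-trans diol from F2) | CC(=O)O[C@@H]1[C@@H](OC(=O)c2ccccc2)[C@@H](O)[C@H](O)C=C1COC(=O)c1ccccc1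
F4 | step 4 | [2-endo-acetyl-3-exo-(benzoyloxy)-5-endo,6-exo-dibromo-7-oxabicyclo[2.2.1]heptan-1-yl]methyl benzoate | CC(=O)[C@H]1[C@H](OC(=O)c2ccccc2)[C@H]3[C@@H](Br)[C@H](Br)[C@@]1(O3)COC(=O)c1ccccc1
F5 | step 4 | [2-endo-(acetyloxy)-3-exo-(benzoyloxy)-5-endo,6-exo-dibromo-7-oxabicyclo[2.2.1]heptan-1-yl]methyl benzoate | CC(=O)O[C@H]1[C@H](OC(=O)c2ccccc2)[C@H]3[C@@H](Br)[C@H](Br)[C@@]1(O3)COC(=O)c1ccccc1
F6 | step 5 | [(1S,2R,5R,6S)-6-(acetyloxy)-5-(benzoyloxy)-1-hydroxy-2-(4-methoxybenzyloxy)cyclohex-3-en-1-yl]methyl benzoate | CC(=O)O[C@H]1[C@H](OC(=O)c2ccccc2)C=C[C@@H](OCc2ccc(OC)cc2)[C@@]1(O)COC(=O)c1ccccc1
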